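## Plan

1. Cuts: the 19 O-benzyl ethers; the interflavan bond C4(top)–C8(middle); the interflavan bond C4(middle)–C8(bottom); and, inside the top unit, ring C at C3–C4 and at O1–C8a. The last cut leaves sulfide 5 (ring A plus C4) and epoxy ether 9 (O1–C2–C3 plus ring B).
2. Forward: ring C of the top unit closes in one pot by a [3+3] union of 5 and 9. Middle and bottom units come from (−)-epigallocatechin 13 and are joined first (dimer 18). The top unit is then attached to C8 of the middle unit, and hydrogenolysis ends the route.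
3. Enabling feature: in ring A of the top unit, C8a bears the ether oxygen meta to both other ring oxygens and C4 is benzylic to that ring. C8a can therefore be masked as C–F (an SNAr site) and C4 as a sulfur-stabilised carbanion, while the vicinal C2–O1/C3–O pair is stored as a strained trans epoxy ether.
4. Stereochemistry: top C2 from the Shi epoxidation (step 7); top C3 from stereospecific inversion at the acetal carbon (step 8); both C4 centres from anti (3,4-trans) attack on flavan-4-yl cations (steps 12 and 13); all other centres from 13.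

Key step: step 8

Remark: C4 of 12 forms as an epimer mixture. This centre is ionised in step 13, so no control is needed there, and the SMILES of 10, 11 and 12 leave it undefined.

## Route

Step 1
Reactants: 1 1,3,5-trifluorobenzene
Product: 2 1,3-bis(benzyloxy)-5-fluorobenzene
Conditions: BnOH (2.1 equiv), NaH, NMP, 0 → 90 °C
Reagents that add atoms: benzyl alcohol OCc1ccccc1
Why: Twofold SNAr of benzyloxide on the electron-poor trifluoroarene should stop at the difluoride-free diether when the stoichiometry is held at two equivalents.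

Step 2
Reactants: 2 1,3-bis(benzyloxy)-5-fluorobenzene
Product: 3 2,4-bis(benzyloxy)-6-fluorobenzaldehyde
Conditions: POCl3, DMF, 0 → 60 °C; then H2O
Reagents that add atoms: N,N-dimethylformamide CN(C)C=O; water O
Why: Vilsmeier–Haack formylation should occur at the position ortho/para to the two ethers and next to fluorine, which is less hindered than the position between the two benzyloxy groups.

Step 3
Reactants: 3 2,4-bis(benzyloxy)-6-fluorobenzaldehyde
Product: 4 [2,4-bis(benzyloxy)-6-fluorophenyl]methanol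
Conditions: NaBH4, THF/MeOH, 0 °C
Reagents that add atoms: none
Why: Borohydride reduction of an aryl aldehyde to the benzylic alcohol is routine and leaves the aryl fluoride and benzyl ethers untouched.

Step 4
Reactants: 4 [2,4-bis(benzyloxy)-6-fluorophenyl]methanol
Product: 5 2,4-bis(benzyloxy)-6-fluorobenzyl phenyl sulfide
Conditions: PhSSPh, n-Bu3P, THF, 0 °C → rt
Reagents that add atoms: diphenyl disulfide c1ccc(cc1)SSc1ccccc1
Why: Mitsunobu-type phosphine/disulfide thioetherification converts a primary benzylic alcohol into the aryl sulfide under neutral conditions.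

Step 5
Reactants: 6 3,4,5-tris(benzyloxy)benzaldehyde
Product: 7 (E)-1,2,3-tris(benzyloxy)-5-(2-iodoethenyl)benzene
Conditions: CHI3, CrCl2, THF, 0 °C → rt
Reagents that add atoms: iodoform IC(I)I
Why: Takai olefination of aryl aldehydes through the gem-dichromium species should give the (E)-vinyl iodide.

Step 6
Reactants: 7 (E)-1,2,3-tris(benzyloxy)-5-(2-iodoethenyl)benzene
Product: 8 (E)-1,2,3-tris(benzyloxy)-5-[2-(benzyloxy)ethenyl]benzene
Conditions: BnOH, CuI (10 mol %), 3,4,7,8-tetramethyl-1,10-phenanthroline (20 mol %), Cs2CO3, toluene, 80 °C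
Reagents that add atoms: benzyl alcohol OCc1ccccc1
Why: Copper-catalysed Ullmann-type C–O coupling of vinyl iodides with alcohols proceeds with retention of alkene geometry, so the (E)-enol ether is expected.

Step 7
Reactants: 8 (E)-1,2,3-tris(benzyloxy)-5-[2-(benzyloxy)ethenyl]benzene
Product: 9 (2S,3R)-2-(benzyloxy)-3-[3,4,5-tris(benzyloxy)phenyl]oxirane
Conditions: D-fructose-derived Shi ketone (30 mol %), Oxone (2KHSO5·KHSO4·K2SO4), K2CO3, n-Bu4NHSO4, MeCN/dimethoxymethane/aq. borate buffer (pH 10.5), −10 °C; cold pentane/Et2O extraction, dried over K2CO3, used at once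
Reagents that add atoms: potassium peroxymonosulfate [K+].[O-]S(=O)(=O)OO
Why: Shi epoxidation of a trans-disubstituted, electron-rich alkene through the spiro transition state of the chiral dioxirane should deliver oxygen to the face that makes the benzylic carbon R (the sense seen with trans-β-substituted styrenes), with the trans geometry retained.

Step 8
Reactants: 5 2,4-bis(benzyloxy)-6-fluorobenzyl phenyl sulfide; 9 (2S,3R)-2-(benzyloxy)-3-[3,4,5-tris(benzyloxy)phenyl]oxirane
Product: 12 (2R,3S,4RS)-3,5,7-tris(benzyloxy)-4-(phenylsulfanyl)-2-[3,4,5-tris(benzyloxy)phenyl]chromane, via lithiated sulfide 10 (not isolated), via ring-opened lithium alkoxide 11 (not isolated)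
Conditions: n-BuLi, THF, −78 °C; 9, −78 → −20 °C; then KOt-Bu, DMPU, 0 → 50 °C
Reagents that add atoms: none
Why: Proposed new method: α-lithiation of 5 gives the sulfur-stabilised benzylic carbanion 10, which should open the strained epoxy ether 9 by SN2 attack with inversion at the acetal carbon (the future C3), forming C3–C4 and releasing the C2 alkoxide 11; the closest known reaction type is the opening of glycal epoxides (1,2-anhydro sugars) at the anomeric carbon by carbon nucleophiles. After exchange of lithium for potassium the alkoxide should close ring C by 6-exo-trig intramolecular SNAr (Meisenheimer addition–elimination) at C8a–F, a fluorine meta to both benzyloxy groups and so not deactivated by them; pyran closure by alkoxide SNAr on fluorinated ring A precursors is a known way to flavan-3-ols. C2 keeps the configuration of 9 because its C–O bond is never broken, and C3 is fixed by the inversion, so the trans oxirane becomes the 2,3-cis (epi) relationship; C4 forms as an epimer mixture, which is harmless because it is ionised in step 13. Chemoselectivity of the closure is built into the substrate: O3 arrives as a benzyl ether, so O1 is the only oxygen nucleophile and the competing five-membered (dihydrobenzofuran) closure cannot occur. Regioselectivity of the opening (acetal carbon rather than benzylic oxirane carbon) rests on the alkoxy-activated acetal carbon and the absence of a Lewis acid, and the low temperature should hold back alkoxy-shift rearrangement of 9.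

Step 9
Reactants: 13 (−)-epigallocatechin
Product: 14 (2R,3R)-5,7-bis(benzyloxy)-2-[3,4,5-tris(benzyloxy)phenyl]chroman-3-ol
Conditions: BnBr, K2CO3, DMF, degassed, −10 °C → rt
Reagents that add atoms: benzyl bromide BrCc1ccccc1
Why: Williamson etherification with carbonate alkylates the five phenols only, leaving the aliphatic 3-OH free; low temperature and exclusion of air guard C2 against base-induced epimerisation.

Step 10
Reactants: 14 (2R,3R)-5,7-bis(benzyloxy)-2-[3,4,5-tris(benzyloxy)phenyl]chroman-3-ol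
Product: 15 (2R,3R,4S)-5,7-bis(benzyloxy)-4-(2-ethoxyethoxy)-2-[3,4,5-tris(benzyloxy)phenyl]chroman-3-ol
Conditions: DDQ, 2-ethoxyethanol, CH2Cl2, rt
Reagents that add atoms: 2-ethoxyethanol CCOCCO
Why: DDQ benzylic oxidation (hydride abstraction at C4, the cation being stabilised by ring A) with capture by the alcohol anti to the 3-OH should give the 4β ether, as is usual for benzylated flavan-3-ols.

Step 11
Reactants: 15 (2R,3R,4S)-5,7-bis(benzyloxy)-4-(2-ethoxyethoxy)-2-[3,4,5-tris(benzyloxy)phenyl]chroman-3-ol; 16 3,4,5-tris(benzyloxy)benzoic acid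
Product: 17 (2R,3R,4S)-5,7-bis(benzyloxy)-4-(2-ethoxyethoxy)-2-[3,4,5-tris(benzyloxy)phenyl]chroman-3-yl 3,4,5-tris(benzyloxy)benzoate
Conditions: DCC, DMAP, CH2Cl2, rt
Reagents that add atoms: none
Why: Steglich esterification acylates the only free hydroxyl (3-OH) and does not disturb the C4 ether.

Step 12
Reactants: 17 (2R,3R,4S)-5,7-bis(benzyloxy)-4-(2-ethoxyethoxy)-2-[3,4,5-tris(benzyloxy)phenyl]chroman-3-yl 3,4,5-tris(benzyloxy)benzoate; 14 (2R,3R)-5,7-bis(benzyloxy)-2-[3,4,5-tris(benzyloxy)phenyl]chroman-3-ol (3 equiv)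
Product: 18 penta-O-benzyl-3-O-[3,4,5-tris(benzyloxy)benzoyl]epigallocatechin-(4β→8)-penta-O-benzylepigallocatechin
Conditions: TMSOTf (cat.), CH2Cl2, −78 → −40 °C
Reagents that add atoms: none
Why: Lewis-acid ionisation of the C4 ether gives the flavan-4-yl cation, which C8 of 14 should attack in a Friedel–Crafts sense anti to the 3-O-acyl group (helped by acyl participation), setting the 4β (3,4-trans) bond; the excess of 14 suppresses self-condensation.

Step 13
Reactants: 12 (2R,3S,4RS)-3,5,7-tris(benzyloxy)-4-(phenylsulfanyl)-2-[3,4,5-tris(benzyloxy)phenyl]chromane; 18 penta-O-benzyl-3-O-[3,4,5-tris(benzyloxy)benzoyl]epigallocatechin-(4β→8)-penta-O-benzylepigallocatechin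
Product: 19 hexa-O-benzylepigallocatechin-(4β→8)-[penta-O-benzyl-3-O-(tri-O-benzylgalloyl)epigallocatechin]-(4β→8)-penta-O-benzylepigallocatechin
Conditions: AgBF4, CH2Cl2/THF, −20 → 0 °C
Reagents that add atoms: none
Why: Thiophilic activation of the 4-phenylthio group by AgBF4 gives the C4 cation of the top unit, which the free C8 of the upper unit of 18 should attack from the β face, anti to the 3-OBn and 2-aryl groups, so both C4 epimers of 12 converge on the 4β (3,4-trans) linkage.

Step 14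
Reactants: 19 hexa-O-benzylepigallocatechin-(4β→8)-[penta-O-benzyl-3-O-(tri-O-benzylgalloyl)epigallocatechin]-(4β→8)-penta-O-benzylepigallocatechin
Product: 20 epigallocatechin-(4β→8)-epigallocatechin 3-O-gallate-(4β→8)-epigallocatechin (CNP0278699.1)
Conditions: H2 (1 atm), Pd(OH)2/C, THF/MeOH/H2O, rt
Reagents that add atoms: none
Why: Global hydrogenolysis removes all 19 benzyl ethers while the gallate ester and the interflavan bonds are stable to these neutral conditions.

## Compound list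

1 | 1,3,5-trifluorobenzene | Fc1cc(F)cc(F)c1 | starting material
2 | 1,3-bis(benzyloxy)-5-fluorobenzene | Fc1cc(OCc2ccccc2)cc(OCc2ccccc2)c1 | intermediate
3 | 2,4-bis(benzyloxy)-6-fluorobenzaldehyde | O=Cc1c(F)cc(OCc2ccccc2)cc1OCc1ccccc1 | intermediate
4 | [2,4-bis(benzyloxy)-6-fluorophenyl]methanol | OCc1c(F)cc(OCc2ccccc2)cc1OCc1ccccc1 | intermediate
5 | 2,4-bis(benzyloxy)-6-fluorobenzyl phenyl sulfide | c1ccccc1SCc1c(F)cc(OCc2ccccc2)cc1OCc1ccccc1 | intermediate
6 | 3,4,5-tris(benzyloxy)benzaldehyde | O=Cc1cc(OCc2ccccc2)c(OCc2ccccc2)c(OCc2ccccc2)c1 | starting material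
7 | (E)-1,2,3-tris(benzyloxy)-5-(2-iodoethenyl)benzene | I/C=C/c1cc(OCc5ccccc5)c(OCc5ccccc5)c(OCc5ccccc5)c1 | intermediate
8 | (E)-1,2,3-tris(benzyloxy)-5-[2-(benzyloxy)ethenyl]benzene | c1ccccc1CO/C=C/c1cc(OCc5ccccc5)c(OCc5ccccc5)c(OCc5ccccc5)c1 | intermediate
9 | (2S,3R)-2-(benzyloxy)-3-[3,4,5-tris(benzyloxy)phenyl]oxirane (trans epoxy ether) | O1[C@H](c2cc(OCc5ccccc5)c(OCc5ccccc5)c(OCc5ccccc5)c2)[C@H]1OCc1ccccc1 | intermediate
10 | α-lithio derivative of sulfide 5 | [Li]C(Sc1ccccc1)c1c(F)cc(OCc5ccccc5)cc1OCc1ccccc1 | intermediate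
11 | lithium (1R,2S,3RS)-2-(benzyloxy)-3-[2,4-bis(benzyloxy)-6-fluorophenyl]-3-(phenylsulfanyl)-1-[3,4,5-tris(benzyloxy)phenyl]propan-1-olate | [Li+].[O-][C@H](c1cc(OCc5ccccc5)c(OCc5ccccc5)c(OCc5ccccc5)c1)[C@H](OCc1ccccc1)C(Sc1ccccc1)c1c(F)cc(OCc5ccccc5)cc1OCc1ccccc1 | intermediate
12 | (2R,3S,4RS)-3,5,7-tris(benzyloxy)-4-(phenylsulfanyl)-2-[3,4,5-tris(benzyloxy)phenyl]chromane (2,3-cis; 4-phenylthio hexa-O-benzylepigallocatechin, C4 epimers) | c1ccccc1SC1c2c(OCc5ccccc5)cc(OCc5ccccc5)cc2O[C@H](c2cc(OCc5ccccc5)c(OCc5ccccc5)c(OCc5ccccc5)c2)[C@@H]1OCc1ccccc1 | intermediate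
13 | (−)-epigallocatechin, (2R,3R)-2-(3,4,5-trihydroxyphenyl)chromane-3,5,7-triol | O[C@@H]1Cc2c(O)cc(O)cc2O[C@@H]1c1cc(O)c(O)c(O)c1 | starting material
14 | (2R,3R)-5,7-bis(benzyloxy)-2-[3,4,5-tris(benzyloxy)phenyl]chroman-3-ol (penta-O-benzylepigallocatechin) | O[C@@H]1Cc2c(OCc5ccccc5)cc(OCc5ccccc5)cc2O[C@@H]1c1cc(OCc5ccccc5)c(OCc5ccccc5)c(OCc5ccccc5)c1 | intermediate
15 | (2R,3R,4S)-5,7-bis(benzyloxy)-4-(2-ethoxyethoxy)-2-[3,4,5-tris(benzyloxy)phenyl]chroman-3-ol (4β ether) | O[C@@H]1[C@@H](OCCOCC)c2c(OCc5ccccc5)cc(OCc5ccccc5)cc2O[C@@H]1c1cc(OCc5ccccc5)c(OCc5ccccc5)c(OCc5ccccc5)c1 | intermediate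
16 | 3,4,5-tris(benzyloxy)benzoic acid | OC(=O)c1cc(OCc2ccccc2)c(OCc2ccccc2)c(OCc2ccccc2)c1 | starting material
17 | 3-O-[3,4,5-tris(benzyloxy)benzoyl] ester of 15 | O=C(O[C@@H]1[C@@H](OCCOCC)c2c(OCc5ccccc5)cc(OCc5ccccc5)cc2O[C@@H]1c1cc(OCc5ccccc5)c(OCc5ccccc5)c(OCc5ccccc5)c1)c1cc(OCc5ccccc5)c(OCc5ccccc5)c(OCc5ccccc5)c1 | intermediate
18 | penta-O-benzyl-3-O-[3,4,5-tris(benzyloxy)benzoyl]epigallocatechin-(4β→8)-penta-O-benzylepigallocatechin (lower 3-OH free) | O=C(O[C@@H]1[C@@H](c2c(OCc5ccccc5)cc(OCc5ccccc5)c3c2O[C@H](c2cc(OCc5ccccc5)c(OCc5ccccc5)c(OCc5ccccc5)c2)[C@H](O)C3)c2c(OCc5ccccc5)cc(OCc5ccccc5)cc2O[C@@H]1c1cc(OCc5ccccc5)c(OCc5ccccc5)c(OCc5ccccc5)c1)c1cc(OCc5ccccc5)c(OCc5ccccc5)c(OCc5ccccc5)c1 | intermediate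
19 | hexa-O-benzylepigallocatechin-(4β→8)-[penta-O-benzyl-3-O-(tri-O-benzylgalloyl)epigallocatechin]-(4β→8)-penta-O-benzylepigallocatechin | O=C(O[C@@H]1[C@@H](c2c(OCc5ccccc5)cc(OCc5ccccc5)c3c2O[C@H](c2cc(OCc5ccccc5)c(OCc5ccccc5)c(OCc5ccccc5)c2)[C@H](O)C3)c2c(OCc5ccccc5)cc(OCc5ccccc5)c([C@H]3c4c(OCc5ccccc5)cc(OCc5ccccc5)cc4O[C@H](c4cc(OCc5ccccc5)c(OCc5ccccc5)c(OCc5ccccc5)c4)[C@@H]3OCc5ccccc5)c2O[C@@H]1c1cc(OCc5ccccc5)c(OCc5ccccc5)c(OCc5ccccc5)c1)c1cc(OCc5ccccc5)c(OCc5ccccc5)c(OCc5ccccc5)c1 | intermediate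
20 | epigallocatechin-(4β→8)-epigallocatechin 3-O-gallate-(4β→8)-epigallocatechin (CNP0278699.1) | O=C(O[C@@H]1[C@@H](c2c(O)cc(O)c3c2O[C@H](c2cc(O)c(O)c(O)c2)[C@H](O)C3)c2c(O)cc(O)c([C@H]3c4c(O)cc(O)cc4O[C@H](c4cc(O)c(O)c(O)c4)[C@@H]3O)c2O[C@@H]1c1cc(O)c(O)c(O)c1)c1cc(O)c(O)c(O)c1 | target

## Summary

Total step count: 14.
Longest linear sequence: 7 steps (steps 1, 2, 3, 4, 8, 13, 14).

Steps most likely to fail:

1. Step 8. The carbanion may attack the benzylic oxirane carbon, or may induce alkoxy-shift rearrangement or deprotonation of the epoxy ether before C–C bond formation, and the alkoxide may then fail to displace fluoride. Fallback with known chemistry, setting out from 14: O-benzylation of the 3-OH (NaH, BnBr, DMF) should give hexa-O-benzylepigallocatechin F1. DDQ oxidation in the presence of 2-ethoxyethanol should give its 4β-(2-ethoxyethoxy) ether F2. F2 then takes the place of 12 in the union with 18 (TMSOTf, CH2Cl2, −78 °C), and the route is rejoined at 19.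

2. Step 7. The epoxy ether may be lost by hydrolysis or alkoxy-shift rearrangement in the buffered aqueous medium, or facial selectivity may be poor. Fallback, setting out from 8: epoxidation with acetone-free dimethyldioxirane in CH2Cl2 at −40 °C gives 9 as a racemate, that is together with the (2R,3S)-epoxy ether F3. Step 8 then gives 12 together with its enantiomer, the (2S,3R,4RS)-sulfide F4. Union with enantiopure 18 under the conditions of step 13 turns the pair into 19 and the diastereomeric trimer F5, whose top unit has the 2S,3S,4S configuration. Chromatographic separation of the two diastereomers rejoins the route at 19, so absolute control by the catalyst is replaced by resolution through the enantiopure dimer.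

3. Step 13. The cation from 12 may be captured by ring A of another molecule of 12 or by the C6 positions of 18, leading to oligomers and regioisomers. Fallback, setting out from 12 and 17: the order of assembly is reversed so that both nucleophiles are monomers. Soft activation of the sulfide with DMTSF (dimethyl(methylthio)sulfonium tetrafluoroborate) and 2,6-di-tert-butyl-4-methylpyridine (CH2Cl2, −40 °C) in the presence of 17 should give the top–middle dimer, hexa-O-benzylepigallocatechin-(4β→8)-[4β-(2-ethoxyethoxy)penta-O-benzyl-3-O-(tri-O-benzylgalloyl)epigallocatechin] F6, with the C4 ether of the middle unit left intact. Ionisation of that ether with TMSOTf in the presence of excess 14 (CH2Cl2, −78 °C) then forms the second interflavan bond and rejoins the route at 19.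

## Further compounds

F1 | step 8 | (2R,3R)-3,5,7-tris(benzyloxy)-2-[3,4,5-tris(benzyloxy)phenyl]chromane (hexa-O-benzylepigallocatechin) | c1ccccc1CO[C@@H]1Cc2c(OCc5ccccc5)cc(OCc5ccccc5)cc2O[C@@H]1c1cc(OCc5ccccc5)c(OCc5ccccc5)c(OCc5ccccc5)c1
F2 | step 8 | 4β-(2-ethoxyethoxy) ether of F1 | c1ccccc1CO[C@@H]1[C@@H](OCCOCC)c2c(OCc5ccccc5)cc(OCc5ccccc5)cc2O[C@@H]1c1cc(OCc5ccccc5)c(OCc5ccccc5)c(OCc5ccccc5)c1
F3 | step 7 | (2R,3S)-2-(benzyloxy)-3-[3,4,5-tris(benzyloxy)phenyl]oxirane (enantiomer of 9) | O1[C@@H](c2cc(OCc5ccccc5)c(OCc5ccccc5)c(OCc5ccccc5)c2)[C@@H]1OCc1ccccc1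
F4 | step 7 | (2S,3R,4RS)-3,5,7-tris(benzyloxy)-4-(phenylsulfanyl)-2-[3,4,5-tris(benzyloxy)phenyl]chromane (enantiomer of 12) | c1ccccc1SC1c2c(OCc5ccccc5)cc(OCc5ccccc5)cc2O[C@@H](c2cc(OCc5ccccc5)c(OCc5ccccc5)c(OCc5ccccc5)c2)[C@H]1OCc1ccccc1
F5 | step 7 | diastereomer of 19 with a (2S,3S,4S) top unit | O=C(O[C@@H]1[C@@H](c2c(OCc5ccccc5)cc(OCc5ccccc5)c3c2O[C@H](c2cc(OCc5ccccc5)c(OCc5ccccc5)c(OCc5ccccc5)c2)[C@H](O)C3)c2c(OCc5ccccc5)cc(OCc5ccccc5)c([C@@H]3c4c(OCc5ccccc5)cc(OCc5ccccc5)cc4O[C@@H](c4cc(OCc5ccccc5)c(OCc5ccccc5)c(OCc5ccccc5)c4)[C@H]3OCc5ccccc5)c2O[C@@H]1c1cc(OCc5ccccc5)c(OCc5ccccc5)c(OCc5ccccc5)c1)c1cc(OCc5ccccc5)c(OCc5ccccc5)c(OCc5ccccc5)c1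
F6 | step 13 | hexa-O-benzylepigallocatechin-(4β→8)-[4β-(2-ethoxyethoxy)penta-O-benzyl-3-O-(tri-O-benzylgalloyl)epigallocatechin] | O=C(O[C@@H]1[C@@H](OCCOCC)c2c(OCc5ccccc5)cc(OCc5ccccc5)c([C@H]3c4c(OCc5ccccc5)cc(OCc5ccccc5)cc4O[C@H](c4cc(OCc5ccccc5)c(OCc5ccccc5)c(OCc5ccccc5)c4)[C@@H]3OCc5ccccc5)c2O[C@@H]1c1cc(OCc5ccccc5)c(OCc5ccccc5)c(OCc5ccccc5)c1)c1cc(OCc5ccccc5)c(OCc5ccccc5)c(OCc5ccccc5)c1
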